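Atom labels: unprimed atoms belong to the NH indole (indole A), primed atoms to the N-linked dibromoindole (indole B).
Cuts: N1–CO2Me, C2'–Br and C3–Br go first (indole B back to its oxindole, indole A back to an N-acylindoline). The benzene ring of indole A is then opened at C3a–C7a and C4–C5, and N1–C2 and N1'–C(sp) are cut last.
Enabling feature: the edge C7(OMe)–C6(H)–C5(Br)–C4(N1') of the benzene ring of indole A, with C7a–N1 beside it, maps onto C4–C5–C6 of 6-bromo-4-methoxypyridazin-3-amine plus the nitrogen-bearing carbon of an ynamide. The crowded C4–N1' bond can therefore be installed early as an unhindered N–C(sp) bond.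
Forward: 5-bromooxindole (ring B) is N-alkynylated and the chain is joined to the diazine nitrogen. One thermal [4+2]/–N2 event then builds the benzene ring and the five-membered ring of indoline A together.
Endgame: dehydrogenation, C3 bromination while ring B is still a lactam, lactam to 2'-bromoindole, N1 deprotection.
Stereochemistry: there is no stereocentre; the only stereogenic element is the hindered C4–N1' axis, which forms without control.

Key step: step 7

Assumption: the target string carries no axial descriptor, so the C4–N1' axis is left uncontrolled and the product is taken as the racemate.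

Step 1
Reactants: 1 4,6-dibromopyridazin-3-amine
Product: 2 6-bromo-4-methoxypyridazin-3-amine
Conditions: NaOMe (1.05 equiv), MeOH, 65 °C
Reagents that add atoms: sodium methoxide, [Na+].[O-]C
Why: Nucleophilic aromatic substitution by addition–elimination, in which the C4 bromide lies para to N1 and 4-halopyridazines outrun 3- and 6-halopyridazines towards alkoxides, while C6 is further deactivated as the position para to the amino donor, so one equivalent of methoxide should exchange only the C4 bromide, as it does on the 4-bromo-6-chloro analogue.

Step 2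
Reactants: 2 6-bromo-4-methoxypyridazin-3-amine
Product: 3 methyl (6-bromo-4-methoxypyridazin-3-yl)carbamate
Conditions: ClCO2Me (1.2 equiv), pyridine (solvent), 0 °C to rt
Reagents that add atoms: methyl chloroformate, COC(=O)Cl
Why: N-acylation of a hetaryl amine with a chloroformate, in which the first carbamoyl group lowers the nucleophilicity of nitrogen enough to hold the reaction at mono-acylation and leaves an N–H acidic enough for step 6.

Step 3
Reactants: 4 tert-butyl(but-3-yn-1-yloxy)dimethylsilane
Product: 5 [(4-bromobut-3-yn-1-yl)oxy](tert-butyl)dimethylsilane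
Conditions: NBS (1.1 equiv), AgNO3 (10 mol%), acetone, rt, dark
Reagents that add atoms: N-bromosuccinimide, O=C1CCC(=O)N1Br
Why: Silver-catalysed electrophilic bromination of a terminal alkyne (silver acetylide plus NBS), the standard entry to 1-bromoalkynes, which leaves a TBS ether untouched.

Step 4
Reactants: 5 [(4-bromobut-3-yn-1-yl)oxy](tert-butyl)dimethylsilane; 6 5-bromoindolin-2-one
Product: 7 5-bromo-1-{4-[(tert-butyldimethylsilyl)oxy]but-1-yn-1-yl}indolin-2-one
Conditions: CuSO4·5H2O (10 mol%), 1,10-phenanthroline (20 mol%), K3PO4 (2 equiv), toluene, 75 °C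
Reagents that add atoms: none
Why: Copper-catalysed N-alkynylation of a lactam with a 1-bromoalkyne (Ullmann–Goldberg-type C(sp)–N coupling), in which copper amidates of oxindoles are known from the related N-arylation to react at nitrogen and not at C3', the alkynyl bromide reacts far faster than the aryl bromide at this temperature, and the silyl ether keeps the hydroxyl group from adding to the new ynamide.

Step 5
Reactants: 7 5-bromo-1-{4-[(tert-butyldimethylsilyl)oxy]but-1-yn-1-yl}indolin-2-one
Product: 8 5-bromo-1-(4-hydroxybut-1-yn-1-yl)indolin-2-one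
Conditions: TBAF/AcOH (1:1, 1.2 equiv), THF, 0 °C
Reagents that add atoms: none
Why: Fluoride-induced desilylation, buffered with acetic acid so that the medium neither deprotonates C3'–H2 of the oxindole nor becomes acidic enough at 0 °C to protonate the ynamide.

Step 6
Reactants: 3 methyl (6-bromo-4-methoxypyridazin-3-yl)carbamate; 8 5-bromo-1-(4-hydroxybut-1-yn-1-yl)indolin-2-one
Product: 9 methyl N-(6-bromo-4-methoxypyridazin-3-yl)-N-[4-(5-bromo-2-oxoindolin-1-yl)but-3-yn-1-yl]carbamate
Conditions: PPh3, DIAD, THF, 0 °C to rt
Reagents that add atoms: none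
Why: Mitsunobu N-alkylation, in which the N–H of the hetaryl carbamate is the only proton acidic enough to protonate the betaine (C3'–H2 is far less acidic), the alcohol is primary, and the neutral medium spares both the ynamide and the oxindole CH2, which a base-mediated alkylation would not.

Step 7
Reactants: 9 methyl N-(6-bromo-4-methoxypyridazin-3-yl)-N-[4-(5-bromo-2-oxoindolin-1-yl)but-3-yn-1-yl]carbamate
Product: 11 methyl 5-bromo-4-(5-bromo-2-oxoindolin-1-yl)-7-methoxyindoline-1-carboxylate, via diazabicyclo[2.2.2]octatriene cycloadduct 10 (not isolated)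
Conditions: 1,3,5-triisopropylbenzene (0.01 M, dry, degassed), BHT (0.1 equiv), Ar, 200 °C
Reagents that add atoms: none
Why: The pyridazine is the 4π partner (its LUMO lowered by the two ring nitrogens, the C6 bromide and the carbamoyl group that ties up the amino lone pair) and the ynamide the 2π partner (its HOMO raised by N1'), so heating should bring about an inverse-demand intramolecular Diels–Alder addition across diazine C3 and C6 to give the 2,3-diazabicyclo[2.2.2]octatriene 10, which loses N2 at once by retro-Diels–Alder reaction and emerges as the arene 11. The closest known reaction type is the thermal alkyne–1,2-diazine cycloaddition of N-acyl-N-(but-3-ynyl)pyridazin-3-amines to N-acylindolines, and ynamines and ynamides are established 2π partners of pyridazines, pyrimidines and triazines, so what is extended here is only the pairing of an amide nitrogen on the distal alkyne carbon with a bromide on the diazine carbon it meets. The five-membered ring closes as the fused ring of the intramolecular [4+2] event through the C3a–C7a bond (three-atom N–CH2–CH2 tether), and the benzene ring arises by ring transformation, the four diazine carbons and the two alkyne carbons being kept after cycloreversion, with C4–C5 as its second new bond. No stereocentre is created, because both bridgeheads of 10 return to sp2, and the C4–N1' axis forms as the racemate. The step needs regioselectivity, and the tether secures it: it is too short for a bridged transition state, so the nitrogen-bearing alkyne carbon can only meet C6 and the order OMe, H, Br, N1' around the new ring is fixed. It also needs the ynamide to outlive the heating, which the lactam acyl group on N1', high dilution, dry degassed solvent, base-washed glass and BHT are meant to secure.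

Step 8
Reactants: 11 methyl 5-bromo-4-(5-bromo-2-oxoindolin-1-yl)-7-methoxyindoline-1-carboxylate
Product: 12 methyl 5-bromo-4-(5-bromo-2-oxoindolin-1-yl)-7-methoxy-1H-indole-1-carboxylate
Conditions: DDQ (2.5 equiv), 1,4-dioxane, 100 °C
Reagents that add atoms: none
Why: DDQ dehydrogenation of an N-acylindoline (hydride abstraction beside the arene and nitrogen, then proton loss) is driven by aromatisation to the indole, whereas the only other ring sp3 C–H bonds, C3'–H2, would have to give a cation next to a carbonyl group and should be left alone.

Step 9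
Reactants: 12 methyl 5-bromo-4-(5-bromo-2-oxoindolin-1-yl)-7-methoxy-1H-indole-1-carboxylate
Product: 13 methyl 3,5-dibromo-4-(5-bromo-2-oxoindolin-1-yl)-7-methoxy-1H-indole-1-carboxylate
Conditions: NBS (1.0 equiv), DMF, 0 °C to rt, dark
Reagents that add atoms: N-bromosuccinimide, O=C1CCC(=O)N1Br
Why: Electrophilic aromatic bromination at the enamide-like C3 of an N-acylindole, still the most nucleophilic carbon of 12 because ring B is held at the lactam level (its arene is deactivated and blocked at C5', its CH2 brominates only through slow enolisation) and C6 is squeezed between OMe and Br, so one equivalent of NBS under ionic conditions should stop at the 3-bromide.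

Step 10
Reactants: 13 methyl 3,5-dibromo-4-(5-bromo-2-oxoindolin-1-yl)-7-methoxy-1H-indole-1-carboxylate
Product: 14 methyl 3,5-dibromo-4-(2,5-dibromo-1H-indol-1-yl)-7-methoxy-1H-indole-1-carboxylate
Conditions: POBr3 (2.5 equiv, freshly purified), 1,2-dichloroethane, 80 °C; cold aq NaHCO3 quench
Reagents that add atoms: phosphoryl bromide, O=P(Br)(Br)Br
Why: Deoxygenative bromination of a lactam with POBr3 (Vilsmeier-type O-phosphorylation, bromide addition–elimination at C2', loss of a C3' proton) is the standard conversion of N-substituted oxindoles into 2-bromoindoles that keep C3'–H, and the N1 carbamate protects the 3-bromoindole of ring A against acid-induced bromine migration.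

Step 11
Reactants: 14 methyl 3,5-dibromo-4-(2,5-dibromo-1H-indol-1-yl)-7-methoxy-1H-indole-1-carboxylate
Product: 15 3,5-dibromo-4-(2,5-dibromo-1H-indol-1-yl)-7-methoxy-1H-indole (CNP0191258.0)
Conditions: K2CO3 (0.2 equiv), MeOH/THF, rt
Reagents that add atoms: none
Why: Base-catalysed methanolysis of an N-acylindole (acyl transfer to methoxide with indolide as a good leaving group) runs at room temperature and touches neither the four C–Br bonds nor the methyl ether.

Compound list
1 | 4,6-dibromopyridazin-3-amine | Nc1nnc(Br)cc1Br | starting material
2 | 6-bromo-4-methoxypyridazin-3-amine | COc1cc(Br)nnc1N | intermediate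
3 | methyl (6-bromo-4-methoxypyridazin-3-yl)carbamate | COc1cc(Br)nnc1NC(=O)OC | intermediate
4 | tert-butyl(but-3-yn-1-yloxy)dimethylsilane (commercial TBS ether of but-3-yn-1-ol) | C#CCCO[Si](C)(C)C(C)(C)C | starting material
5 | [(4-bromobut-3-yn-1-yl)oxy](tert-butyl)dimethylsilane | BrC#CCCO[Si](C)(C)C(C)(C)C | intermediate
6 | 5-bromoindolin-2-one | O=C1Cc2cc(Br)ccc2N1 | starting material
7 | 5-bromo-1-{4-[(tert-butyldimethylsilyl)oxy]but-1-yn-1-yl}indolin-2-one | O=C1Cc2cc(Br)ccc2N1C#CCCO[Si](C)(C)C(C)(C)C | intermediate
8 | 5-bromo-1-(4-hydroxybut-1-yn-1-yl)indolin-2-one | O=C1Cc2cc(Br)ccc2N1C#CCCO | intermediate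
9 | methyl N-(6-bromo-4-methoxypyridazin-3-yl)-N-[4-(5-bromo-2-oxoindolin-1-yl)but-3-yn-1-yl]carbamate | COc1cc(Br)nnc1N(C(=O)OC)CCC#CN1C(=O)Cc2cc(Br)ccc21 | intermediate
10 | 2,3-diazabicyclo[2.2.2]octa-2,5,7-triene cycloadduct of 9 (bridgeheads: former diazine C3 bearing the carbamate nitrogen and former C6 bearing Br; N=N bridge; MeO-substituted alkene bridge; second alkene bridge carries the oxindol-1-yl group and is fused to the pyrrolidine ring; racemic, transient) | COC1=CC2(Br)N=NC13N(C(=O)OC)CCC3=C2N4C(=O)Cc5cc(Br)ccc45 | intermediate
11 | methyl 5-bromo-4-(5-bromo-2-oxoindolin-1-yl)-7-methoxyindoline-1-carboxylate | COc1cc(Br)c(N2C(=O)Cc3cc(Br)ccc32)c2c1N(C(=O)OC)CC2 | intermediate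
12 | methyl 5-bromo-4-(5-bromo-2-oxoindolin-1-yl)-7-methoxy-1H-indole-1-carboxylate | COc1cc(Br)c(N2C(=O)Cc3cc(Br)ccc32)c2ccn(C(=O)OC)c12 | intermediate
13 | methyl 3,5-dibromo-4-(5-bromo-2-oxoindolin-1-yl)-7-methoxy-1H-indole-1-carboxylate | COc1cc(Br)c(N2C(=O)Cc3cc(Br)ccc32)c2c(Br)cn(C(=O)OC)c12 | intermediate
14 | methyl 3,5-dibromo-4-(2,5-dibromo-1H-indol-1-yl)-7-methoxy-1H-indole-1-carboxylate | COc1cc(Br)c(-n2c(Br)cc3cc(Br)ccc32)c2c(Br)cn(C(=O)OC)c12 | intermediate
15 | 3,5-dibromo-4-(2,5-dibromo-1H-indol-1-yl)-7-methoxy-1H-indole | COc1cc(Br)c(-n2c(Br)cc3cc(Br)ccc32)c2c(Br)c[nH]c12 | target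

Total step count: 11.
Longest linear sequence: 9 steps (4 → 5 → 7 → 8 → 9 → 11 → 12 → 13 → 14 → 15). The diazine branch (steps 1 and 2) joins at step 6.

Steps most likely to fail

Step 7.
- What may go wrong: the ynamide may break down thermally or be hydrated before the diazine reacts, since the diazine carries two donor groups (OMe and acylamino). Bond formation between two fully substituted carbons (C4 and C5) may also be sterically retarded.
- Fallback (sets out from 3, returns at 11): the diazine-to-benzene ring transformation is kept, but it is run with a thermally inert alkyne, and the C4–N1' bond is made afterwards.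
- Mitsunobu alkylation of 3 with commercial 4-(trimethylsilyl)but-3-yn-1-ol (C[Si](C)(C)C#CCCO) should give methyl N-(6-bromo-4-methoxypyridazin-3-yl)-N-[4-(trimethylsilyl)but-3-yn-1-yl]carbamate F1.
- Heating F1 in 1,3,5-triisopropylbenzene at 230 °C should pass through the silyl-substituted diazabicyclooctatriene cycloadduct F2 and deliver methyl 5-bromo-7-methoxy-4-(trimethylsilyl)indoline-1-carboxylate F3.
- ICl in CH2Cl2 at 0 °C should replace silicon by iodine at the ipso carbon, which lies para to OMe, to give methyl 5-bromo-4-iodo-7-methoxyindoline-1-carboxylate F4.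
- A Goldberg amidation of F4 with 6 (CuI, trans-N,N'-dimethylcyclohexane-1,2-diamine, K2CO3, dioxane, 100 °C) should be selective for C–I over the C–Br bonds and for nitrogen over C3' of the oxindole, and it returns to 11.

Step 4.
- What may go wrong: deprotonation at C3', bromine transfer from the bromoalkyne to the resulting enolate, and homocoupling of the bromoalkyne may all outrun the slow cupration of the lactam nitrogen.
- Fallback (sets out from 6, returns at 7): the bromoalkyne is abandoned for an electrophile that donates no positive bromine. The N–C bond is then formed as a vinylic amidation, followed by elimination.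
- Ramirez dibromo-olefination of commercial 3-[(tert-butyldimethylsilyl)oxy]propanal (O=CCCO[Si](C)(C)C(C)(C)C) with CBr4/PPh3 in CH2Cl2 at 0 °C should give tert-butyl[(4,4-dibromobut-3-en-1-yl)oxy]dimethylsilane F5.
- Coupling of F5 with 6 uses CuI, N,N'-dimethylethylenediamine and Cs2CO3 in dioxane at 65 °C, the catalyst family that is N-selective for oxindoles. It should substitute the less hindered bromide to give 5-bromo-1-{(Z)-1-bromo-4-[(tert-butyldimethylsilyl)oxy]but-1-en-1-yl}indolin-2-one F6.
- F6 should lose HBr by anti elimination in the same flask to give 7.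

Step 9.
- What may go wrong: site selectivity may be lost, with bromination at the enolisable C3'–H2 or at C6 competing with the peri-hindered, acyl-deactivated C3.
- Fallback (sets out from 12, returns at 15): the order of events is changed so that C3 is brominated on the far more nucleophilic free indole.
- Methanolysis of 12 (K2CO3, MeOH) should give 5-bromo-1-(5-bromo-7-methoxy-1H-indol-4-yl)indolin-2-one F7.
- NBS (1.0 equiv) in THF at −78 °C should then give 5-bromo-1-(3,5-dibromo-7-methoxy-1H-indol-4-yl)indolin-2-one F8.
- POBr3 buffered with imidazole in 1,2-dichloroethane at 80 °C should convert the lactam of F8 directly into the 2'-bromoindole 15. The buffer is there to suppress acid-induced migration of the C3 bromine.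

Further compounds
F1 | step 7 | methyl N-(6-bromo-4-methoxypyridazin-3-yl)-N-[4-(trimethylsilyl)but-3-yn-1-yl]carbamate | COc1cc(Br)nnc1N(C(=O)OC)CCC#C[Si](C)(C)C
F2 | step 7 | silyl-substituted 2,3-diazabicyclo[2.2.2]octa-2,5,7-triene cycloadduct of F1 (racemic, transient) | COC1=CC2(Br)N=NC13N(C(=O)OC)CCC3=C2[Si](C)(C)C
F3 | step 7 | methyl 5-bromo-7-methoxy-4-(trimethylsilyl)indoline-1-carboxylate | COc1cc(Br)c([Si](C)(C)C)c2c1N(C(=O)OC)CC2
F4 | step 7 | methyl 5-bromo-4-iodo-7-methoxyindoline-1-carboxylate | COc1cc(Br)c(I)c2c1N(C(=O)OC)CC2
F5 | step 4 | tert-butyl[(4,4-dibromobut-3-en-1-yl)oxy]dimethylsilane | BrC(Br)=CCCO[Si](C)(C)C(C)(C)C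
F6 | step 4 | 5-bromo-1-{(Z)-1-bromo-4-[(tert-butyldimethylsilyl)oxy]but-1-en-1-yl}indolin-2-one | O=C1Cc2cc(Br)ccc2N1/C(Br)=C/CCO[Si](C)(C)C(C)(C)C
F7 | step 9 | 5-bromo-1-(5-bromo-7-methoxy-1H-indol-4-yl)indolin-2-one | COc1cc(Br)c(N2C(=O)Cc3cc(Br)ccc32)c2cc[nH]c12
F8 | step 9 | 5-bromo-1-(3,5-dibromo-7-methoxy-1H-indol-4-yl)indolin-2-one | COc1cc(Br)c(N2C(=O)Cc3cc(Br)ccc32)c2c(Br)c[nH]c12
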